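## Retrosynthetic overview

1. The target comes from its benzylic acetate by C–O hydrogenolysis; the acetate comes from the α-(hydroxybenzyl) lactone, in which the 3,4-trans relationship is already in place.
2. Key C–C disconnection: the C3–benzylic carbon bond, made by an intermolecular aldol addition of the lithium enolate of (R)-4-(3,4,5-trimethoxybenzyl)butyrolactone to 3,4,5-trimethoxybenzaldehyde, anti to the C4 benzyl group.
3. The (R)-lactone comes from lactonisation of a γ-hydroxy tert-butyl ester, itself from Evans alkylation of the N-(3-arylpropanoyl)-(S)-4-benzyloxazolidinone with tert-butyl bromoacetate (this sets C4).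
4. The acyl unit comes from 3,4,5-trimethoxycinnamic acid by hydrogenation.
5. Ring order: only one ring is built, the butyrolactone (step 6); both arenes are bought.

Assumption: the carbinol carbon created in the aldol step is carried as a mixture of both epimers, because it becomes CH2 in the last step; it is left undefined in the SMILES of 15 and 16.

## Route

Step 1
Reactants: 1 (E)-3,4,5-trimethoxycinnamic acid
Product: 2 3-(3,4,5-trimethoxyphenyl)propanoic acid
Conditions: H2 (1 atm), Pd/C (10 wt %), MeOH, rt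
Reagents that add atoms: none
Why: Catalytic hydrogenation saturates the conjugated alkene cleanly while the arene, the methyl ethers and the acid are untouched; no stereocentre is formed.

Step 2
Reactants: 2 3-(3,4,5-trimethoxyphenyl)propanoic acid; 3 (4S)-4-benzyl-1,3-oxazolidin-2-one
Product: 5 (4S)-4-benzyl-3-[3-(3,4,5-trimethoxyphenyl)propanoyl]-1,3-oxazolidin-2-one, via mixed pivalic anhydride 4 (not isolated)
Conditions: PivCl, Et3N, THF, −20 °C; then 3, LiCl, −20 °C to rt
Reagents that add atoms: none
Why: N-Acylation of the oxazolidinone through the mixed anhydride occurs at the unhindered acyl carbon (LiCl/Et3N activation), and the auxiliary stereocentre is not touched.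

Step 3
Reactants: 5 (4S)-4-benzyl-3-[3-(3,4,5-trimethoxyphenyl)propanoyl]-1,3-oxazolidin-2-one; 6 tert-butyl bromoacetate
Product: 8 tert-butyl (3R)-4-[(4S)-4-benzyl-2-oxo-1,3-oxazolidin-3-yl]-4-oxo-3-(3,4,5-trimethoxybenzyl)butanoate, via sodium Z-enolate 7 (not isolated)
Conditions: NaN(SiMe3)2 (1.1 equiv), THF, −78 °C; then 6 (2 equiv), −78 to −50 °C; chromatography or crystallisation to one diastereomer
Reagents that add atoms: none
Why: Evans asymmetric alkylation, in which the chelated Z-enolate is alkylated on the face opposite the C4 benzyl group of the auxiliary, setting the new centre as (3R) (the future C4 of the lactone) with high diastereoselectivity.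

Step 4
Reactants: 8 tert-butyl (3R)-4-[(4S)-4-benzyl-2-oxo-1,3-oxazolidin-3-yl]-4-oxo-3-(3,4,5-trimethoxybenzyl)butanoate
Product: 10 (2R)-4-tert-butoxy-4-oxo-2-(3,4,5-trimethoxybenzyl)butanoic acid, via peroxy acid 9 (not isolated)
Conditions: LiOH·H2O (2 equiv), 30% aq. H2O2 (4 equiv), THF/H2O 3:1, 0 °C; then aq. Na2SO3; then 1 M HCl to pH 3
Reagents that add atoms: hydrogen peroxide, OO
Why: Hydroperoxide cleavage of the imide attacks the exocyclic carbonyl selectively, the peracid is reduced by sulfite, and the tert-butyl ester and the α-stereocentre survive the cold, weakly basic conditions.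

Step 5
Reactants: 10 (2R)-4-tert-butoxy-4-oxo-2-(3,4,5-trimethoxybenzyl)butanoic acid
Product: 11 tert-butyl (3R)-3-(hydroxymethyl)-4-(3,4,5-trimethoxyphenyl)butanoate
Conditions: BH3·SMe2 (1.5 equiv), THF, 0 °C to rt; then H2O
Reagents that add atoms: none
Why: Chemoselective borane reduction converts the free carboxylic acid to the primary alcohol much faster than it touches the tert-butyl ester, and the stereocentre is not involved.

Step 6
Reactants: 11 tert-butyl (3R)-3-(hydroxymethyl)-4-(3,4,5-trimethoxyphenyl)butanoate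
Product: 12 (4R)-4-(3,4,5-trimethoxybenzyl)oxolan-2-one
Conditions: p-TsOH·H2O (10 mol %), toluene, 80 °C
Reagents that add atoms: none
Why: Acid-catalysed lactonisation of the γ-hydroxy ester closes the five-membered ring with loss of the tert-butyl group, leaving the (R) centre unchanged.

Step 7
Reactants: 12 (4R)-4-(3,4,5-trimethoxybenzyl)oxolan-2-one; 13 3,4,5-trimethoxybenzaldehyde
Product: 15 (3S,4R)-3-[hydroxy(3,4,5-trimethoxyphenyl)methyl]-4-(3,4,5-trimethoxybenzyl)oxolan-2-one as both carbinol epimers, via lithium enolate 14 (not isolated)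
Conditions: LiN(iPr)2 (LDA, 1.1 equiv), THF, −78 °C, 45 min; then 13 (1.2 equiv), −78 °C, 1 h; AcOH quench at −78 °C
Reagents that add atoms: none
Why: Kinetic intermolecular aldol addition in which the aldehyde approaches the lactone enolate anti to the C4 benzyl group, setting C3 trans to C4 (the 3S descriptor is the same spatial arrangement as 3R in the target).

Step 8
Reactants: 15 (3S,4R)-3-[hydroxy(3,4,5-trimethoxyphenyl)methyl]-4-(3,4,5-trimethoxybenzyl)oxolan-2-one
Product: 16 [(3S,4R)-2-oxo-4-(3,4,5-trimethoxybenzyl)oxolan-3-yl](3,4,5-trimethoxyphenyl)methyl acetate as both epimers at the acetoxy carbon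
Conditions: Ac2O (3 equiv), pyridine, DMAP (cat.), CH2Cl2, 0 °C to rt
Reagents that add atoms: acetic anhydride, CC(=O)OC(C)=O
Why: DMAP-catalysed O-acetylation blocks retro-aldol and turns the benzylic oxygen into a better leaving group for hydrogenolysis, without touching C3 or C4 under the mild base.

Step 9
Reactants: 16 [(3S,4R)-2-oxo-4-(3,4,5-trimethoxybenzyl)oxolan-3-yl](3,4,5-trimethoxyphenyl)methyl acetate
Product: 17 (3R,4R)-3,4-bis(3,4,5-trimethoxybenzyl)oxolan-2-one, (−)-cubebininolide
Conditions: H2 (3 atm), Pd/C (10 wt %), EtOH/AcOH 9:1, rt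
Reagents that add atoms: none
Why: Catalytic hydrogenolysis cleaves the electron-rich benzylic C–OAc bond to CH2 without strong acid, so Friedel–Crafts cyclisation onto the second arene is avoided and the trans C3/C4 centres are untouched.

## Compound list

1 | (E)-3,4,5-trimethoxycinnamic acid | COc1cc(/C=C/C(=O)O)cc(OC)c1OC | starting material
2 | 3-(3,4,5-trimethoxyphenyl)propanoic acid | COc1cc(CCC(=O)O)cc(OC)c1OC | intermediate
3 | (4S)-4-benzyl-1,3-oxazolidin-2-one | O=C1N[C@@H](Cc2ccccc2)CO1 | starting material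
4 | 3-(3,4,5-trimethoxyphenyl)propanoic pivalic anhydride (not isolated) | COc1cc(CCC(=O)OC(=O)C(C)(C)C)cc(OC)c1OC | intermediate
5 | (4S)-4-benzyl-3-[3-(3,4,5-trimethoxyphenyl)propanoyl]-1,3-oxazolidin-2-one | COc1cc(CCC(=O)N2[C@@H](Cc3ccccc3)COC2=O)cc(OC)c1OC | intermediate
6 | tert-butyl bromoacetate | CC(C)(C)OC(=O)CBr | starting material
7 | sodium Z-enolate of 5 (not isolated) | [Na+].[O-]/C(=C\Cc1cc(OC)c(OC)c(OC)c1)N1[C@@H](Cc2ccccc2)COC1=O | intermediate
8 | tert-butyl (3R)-4-[(4S)-4-benzyl-2-oxo-1,3-oxazolidin-3-yl]-4-oxo-3-(3,4,5-trimethoxybenzyl)butanoate | CC(C)(C)OC(=O)C[C@@H](Cc1cc(OC)c(OC)c(OC)c1)C(=O)N1[C@@H](Cc2ccccc2)COC1=O | intermediate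
9 | (2R)-4-tert-butoxy-4-oxo-2-(3,4,5-trimethoxybenzyl)butaneperoxoic acid (not isolated) | CC(C)(C)OC(=O)C[C@@H](Cc1cc(OC)c(OC)c(OC)c1)C(=O)OO | intermediate
10 | (2R)-4-tert-butoxy-4-oxo-2-(3,4,5-trimethoxybenzyl)butanoic acid | CC(C)(C)OC(=O)C[C@@H](Cc1cc(OC)c(OC)c(OC)c1)C(=O)O | intermediate
11 | tert-butyl (3R)-3-(hydroxymethyl)-4-(3,4,5-trimethoxyphenyl)butanoate | CC(C)(C)OC(=O)C[C@@H](Cc1cc(OC)c(OC)c(OC)c1)CO | intermediate
12 | (4R)-4-(3,4,5-trimethoxybenzyl)oxolan-2-one | COc1cc(C[C@H]2COC(=O)C2)cc(OC)c1OC | intermediate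
13 | 3,4,5-trimethoxybenzaldehyde | COc1cc(C=O)cc(OC)c1OC | starting material
14 | lithium enolate of 12 (not isolated) | [Li+].[O-]C1=C[C@@H](Cc2cc(OC)c(OC)c(OC)c2)CO1 | intermediate
15 | (3S,4R)-3-[hydroxy(3,4,5-trimethoxyphenyl)methyl]-4-(3,4,5-trimethoxybenzyl)oxolan-2-one, both carbinol epimers | COc1cc(C[C@H]2COC(=O)[C@@H]2C(O)c2cc(OC)c(OC)c(OC)c2)cc(OC)c1OC | intermediate
16 | [(3S,4R)-2-oxo-4-(3,4,5-trimethoxybenzyl)oxolan-3-yl](3,4,5-trimethoxyphenyl)methyl acetate, both epimers at the acetoxy carbon | COc1cc(C[C@H]2COC(=O)[C@@H]2C(OC(C)=O)c2cc(OC)c(OC)c(OC)c2)cc(OC)c1OC | intermediate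
17 | (3R,4R)-3,4-bis(3,4,5-trimethoxybenzyl)oxolan-2-one, (−)-cubebininolide | COc1cc(C[C@H]2COC(=O)[C@@H]2Cc2cc(OC)c(OC)c(OC)c2)cc(OC)c1OC | target

## Step count and risks

Total step count: 9. Longest linear sequence: 9 steps (1 to 17).

**Risk 1, step 7 (aldol addition).** The lithium aldolate can revert (retro-aldol) or give low conversion with the electron-rich aldehyde. The fallback sets out from 12 and comes back at 15. It replaces the reversible aldol by an irreversible Claisen-type acylation followed by reduction. Lactone 12 is converted to enolate 14 with LiN(SiMe3)2 (2.2 equiv, THF, −78 °C) and treated with 3,4,5-trimethoxybenzoyl chloride. The product enolate is stable until quench and gives (3S,4R)-3-(3,4,5-trimethoxybenzoyl)-4-(3,4,5-trimethoxybenzyl)oxolan-2-one F4, which settles as the trans isomer because C3 is epimerisable. NaBH4 in MeOH/THF at −20 °C then reduces only the ketone and gives 15.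

**Risk 2, step 9 (hydrogenolysis of the benzylic acetate).** The C–O cleavage may be slow without strong acid, and strong acid invites cyclisation to an aryltetralin. The fallback sets out from 15 and comes back at 17, using radical instead of catalytic deoxygenation. Alcohol 15 is treated with PhOC(S)Cl, pyridine and DMAP in CH2Cl2 to give O-[[(3S,4R)-2-oxo-4-(3,4,5-trimethoxybenzyl)oxolan-3-yl](3,4,5-trimethoxyphenyl)methyl] O-phenyl carbonothioate F5. Bu3SnH with AIBN in toluene at 90 °C (Barton–McCombie) then replaces the benzylic oxygen by hydrogen through a benzylic radical that cannot disturb C3 or C4, giving 17.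

**Risk 3, step 3 (Evans alkylation with tert-butyl bromoacetate).** The α-bromo ester is a moderate electrophile, and incomplete alkylation or enolate decomposition would lower yield and diastereomeric purity. The fallback sets out from 5 (through its enolate 7) and comes back at 12. It uses allyl as a masked acetic acid unit and builds the lactone oxidatively.
- Enolate 7 is alkylated with allyl iodide at −78 °C to give (4S)-4-benzyl-3-[(2S)-2-(3,4,5-trimethoxybenzyl)pent-4-enoyl]-1,3-oxazolidin-2-one F1. The facial selectivity is the same as in step 3; the descriptor differs only through substituent priorities.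
- LiBH4 in Et2O with one equivalent of H2O at 0 °C removes the auxiliary reductively and gives (2S)-2-(3,4,5-trimethoxybenzyl)pent-4-en-1-ol F2.
- OsO4 (cat.) with NaIO4 and 2,6-lutidine in dioxane/H2O cleaves the alkene; the resulting aldehyde closes to (4R)-4-(3,4,5-trimethoxybenzyl)oxolan-2-ol F3 (anomer mixture).
- PhI(OAc)2 with catalytic TEMPO in CH2Cl2 oxidises the lactol to 12.

## Further compounds

F1 | step 3 | (4S)-4-benzyl-3-[(2S)-2-(3,4,5-trimethoxybenzyl)pent-4-enoyl]-1,3-oxazolidin-2-one | C=CC[C@@H](Cc1cc(OC)c(OC)c(OC)c1)C(=O)N1[C@@H](Cc2ccccc2)COC1=O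
F2 | step 3 | (2S)-2-(3,4,5-trimethoxybenzyl)pent-4-en-1-ol | C=CC[C@@H](Cc1cc(OC)c(OC)c(OC)c1)CO
F3 | step 3 | (4R)-4-(3,4,5-trimethoxybenzyl)oxolan-2-ol, anomer mixture | COc1cc(C[C@H]2COC(O)C2)cc(OC)c1OC
F4 | step 7 | (3S,4R)-3-(3,4,5-trimethoxybenzoyl)-4-(3,4,5-trimethoxybenzyl)oxolan-2-one | COc1cc(C[C@H]2COC(=O)[C@@H]2C(=O)c2cc(OC)c(OC)c(OC)c2)cc(OC)c1OC
F5 | step 9 | O-[[(3S,4R)-2-oxo-4-(3,4,5-trimethoxybenzyl)oxolan-3-yl](3,4,5-trimethoxyphenyl)methyl] O-phenyl carbonothioate, both epimers | COc1cc(C[C@H]2COC(=O)[C@@H]2C(OC(=S)Oc2ccccc2)c2cc(OC)c(OC)c(OC)c2)cc(OC)c1OC
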